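Ring A is disconnected as a 2‑methylenepropane‑1,3‑diyl unit, C6–C1(=C16)–C2, that bridges C5 and C3 of a ring B enone (ring A = C1–C6 with C16 on C1; ring B = C3, C4, C7–C10; side chain C11–C15). In one operation a bis‑allylsilane adds conjugately to the exocyclic C5=C4–C3=O unit (bond C5–C6) and then allylates the C3 ketone (bond C2–C3). This closes ring A, sets C4 and leaves the C1=C16 methylene beside an axial C3 carbinol for regiospecific dehydration. The precursor is a ring B 2‑methylenecyclohexanone carrying the C7 methyl, silylated C8 and C12 oxygens and the full C10 side chain as a Weinreb amide.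

Key step: step 14

Remark 1 (notation): TBS = tert‑butyldimethylsilyl; the locants C1–C16 defined above are used for all intermediates.
Remark 2 (assumption): the (S)‑oxazaborolidine is taken to give the (R)‑allylic alcohol, with the 2‑methylvinyl carbon as the large group; otherwise the antipodal catalyst is used.
Remark 3 (chemistry): kinetic protonation of a C3=C4 enolate is expected anti to the C7 methyl and C8 silyloxy groups, which would give the wrong C4 epimer, so step 14 includes an equilibration before ring closure.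
Remark 4 (chemistry): the C12 oxygen is introduced on a lactone that masks the C3 ketone, because an ester enolate cannot be formed selectively beside the free ketone.

Step 1
Reactants: 1 2‑methylcyclohex‑2‑en‑1‑one
Product: 2 (R)‑2‑methylcyclohex‑2‑en‑1‑ol
Conditions: (S)‑1‑methyl‑3,3‑diphenyltetrahydro‑1H,3H‑pyrrolo[1,2‑c][1,3,2]oxazaborole (10 mol%), catecholborane, toluene, −78 °C
Reagents that add atoms: none
Why: Corey–Bakshi–Shibata reduction delivers hydride to one carbonyl face with the 2‑methylvinyl arm as the large substituent, which should set the (R)‑carbinol that becomes C8 with high enantiocontrol.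

Step 2
Reactants: 2 (R)‑2‑methylcyclohex‑2‑en‑1‑ol
Product: 3 (R)‑tert‑butyldimethyl[(2‑methylcyclohex‑2‑en‑1‑yl)oxy]silane
Conditions: TBSCl, imidazole, DMF, rt
Reagents that add atoms: tert‑butyldimethylsilyl chloride, CC(C)(C)[Si](C)(C)Cl
Why: Imidazole‑promoted silylation of a secondary allylic alcohol is routine and keeps the C8 oxygen protected until step 17.

Step 3
Reactants: 3 (R)‑tert‑butyldimethyl[(2‑methylcyclohex‑2‑en‑1‑yl)oxy]silane
Product: 4 (R)‑4‑(TBS‑oxy)‑3‑methylcyclohex‑2‑en‑1‑one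
Conditions: Rh2(caprolactamate)4 (1 mol%), t‑BuOOH, K2CO3 (cat.), CH2Cl2, rt
Reagents that add atoms: tert‑butyl hydroperoxide, CC(C)(C)OO
Why: Catalytic allylic C–H oxidation converts the ring methylene next to the unsubstituted alkene carbon into a carbonyl, so the C3 ketone arises in conjugation with C4=C7 and para to the untouched C8 stereocentre.

Step 4
Reactants: 4 (R)‑4‑(TBS‑oxy)‑3‑methylcyclohex‑2‑en‑1‑one
Product: 6 (4R)‑4‑(TBS‑oxy)‑3‑methyl‑6‑(phenylsulfanyl)cyclohex‑2‑en‑1‑one (both C6 epimers), via lithium dienolate 5 (not isolated)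
Conditions: LiN(i‑Pr)2, THF, −78 °C; then PhSO2SPh, −78 → 0 °C
Reagents that add atoms: S‑phenyl benzenethiosulfonate, O=S(=O)(Sc1ccccc1)c1ccccc1
Why: Kinetic deprotonation of the enone at the alpha‑prime methylene C10 and sulfenylation of the cross‑conjugated enolate (enolate sulfenylation) marks C10 for the later double bond, while the sulfur‑bearing centre is of no stereochemical consequence.

Step 5
Reactants: 6 (4R)‑4‑(TBS‑oxy)‑3‑methyl‑6‑(phenylsulfanyl)cyclohex‑2‑en‑1‑one
Product: 7 (4R,5S)‑4‑(TBS‑oxy)‑5‑methyl‑2‑(phenylsulfanyl)cyclohexan‑1‑one (both C2 epimers)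
Conditions: [(Ph3P)CuH]6, C6H6, H2O, rt
Reagents that add atoms: none
Why: In this Stryker conjugate reduction the C8 silyloxy group is pseudoaxial because of allylic strain with the C7 methyl, so copper hydride should attack C7 from the opposite face and leave the methyl cis to the silyloxy group (C7 S).

Step 6
Reactants: 7 (4R,5S)‑4‑(TBS‑oxy)‑5‑methyl‑2‑(phenylsulfanyl)cyclohexan‑1‑one
Product: 9 (4S,5S)‑4‑(TBS‑oxy)‑5‑methylcyclohex‑2‑en‑1‑one, via sulfoxide 8 (not isolated)
Conditions: m‑ClC6H4CO3H, CH2Cl2, −78 °C; then toluene, 90 °C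
Reagents that add atoms: none
Why: Oxidation to the alpha‑sulfinyl ketone and thermal sulfoxide syn‑elimination can use only the C9 hydrogens, which places the enone at C10=C9 regiospecifically without touching C7 or C8.

Step 7
Reactants: 9 (4S,5S)‑4‑(TBS‑oxy)‑5‑methylcyclohex‑2‑en‑1‑one, 10 methyl (E)‑but‑2‑enoate
Product: 12 methyl (3R)‑3‑[(1S,4S,5R)‑5‑(TBS‑oxy)‑4‑methyl‑2‑oxocyclohexyl]butanoate, via lithium enolate 11 (not isolated)
Conditions: LiBH(s‑Bu)3, THF, −78 °C; then 10, −78 → −40 °C; AcOH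
Reagents that add atoms: none
Why: Conjugate hydride addition to the beta‑unsubstituted enone gives the C3–C10 lithium enolate regiospecifically, and its Michael addition to the E‑crotonate through a closed lithium‑bridged transition state should occur anti to the axial C8 silyloxy group (C10 S) with the relative topicity that gives the required syn C10/C11 arrangement (C11 R at this stage).

Step 8
Reactants: 12 methyl (3R)‑3‑[(1S,4S,5R)‑5‑(TBS‑oxy)‑4‑methyl‑2‑oxocyclohexyl]butanoate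
Product: 14 (4R,4aS,6R,7S,8aR)‑6‑(TBS‑oxy)‑4,7‑dimethyloctahydro‑2H‑chromen‑2‑one, via hydroxy ester 13 (not isolated)
Conditions: NaBH4, CeCl3·7H2O, MeOH, −78 °C; then pyridinium p‑toluenesulfonate (cat.), toluene, 70 °C
Reagents that add atoms: none
Why: Luche‑type borohydride reduction delivers hydride axially to the C3 ketone to give mainly the equatorial alcohol (C3 R), which lactonises onto the ester under mild acid to the trans‑fused delta‑lactone that masks the ketone and fixes the conformation around C11 and C12.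

Step 9
Reactants: 14 (4R,4aS,6R,7S,8aR)‑6‑(TBS‑oxy)‑4,7‑dimethyloctahydro‑2H‑chromen‑2‑one
Product: 16 (3R,4S,4aS,6R,7S,8aR)‑6‑(TBS‑oxy)‑3‑hydroxy‑4,7‑dimethyloctahydro‑2H‑chromen‑2‑one, via potassium enolate 15 (not isolated)
Conditions: KN(SiMe3)2, THF, −78 °C; then 2‑(phenylsulfonyl)‑3‑phenyloxaziridine, −78 °C; AcOH
Reagents that add atoms: 2‑(phenylsulfonyl)‑3‑phenyloxaziridine, O=S(=O)(N1OC1c1ccccc1)c1ccccc1
Why: Davis oxidation of the potassium lactone enolate should bring the bulky oxaziridine to C12 on the face away from the adjacent C11 methyl, which places the new hydroxyl trans to that methyl in the equatorial position (C12 R).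

Step 10
Reactants: 16 (3R,4S,4aS,6R,7S,8aR)‑6‑(TBS‑oxy)‑3‑hydroxy‑4,7‑dimethyloctahydro‑2H‑chromen‑2‑one
Product: 17 (3R,4S,4aS,6R,7S,8aR)‑3,6‑bis(TBS‑oxy)‑4,7‑dimethyloctahydro‑2H‑chromen‑2‑one
Conditions: t‑BuMe2SiOTf, 2,6‑lutidine, CH2Cl2, 0 °C
Reagents that add atoms: tert‑butyldimethylsilyl trifluoromethanesulfonate, CC(C)(C)[Si](C)(C)OS(=O)(=O)C(F)(F)F
Why: Silyl triflate with 2,6‑lutidine silylates the hindered alpha‑hydroxy lactone cleanly and gives the C12 silyl ether of the key‑step precursor.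

Step 11
Reactants: 17 (3R,4S,4aS,6R,7S,8aR)‑3,6‑bis(TBS‑oxy)‑4,7‑dimethyloctahydro‑2H‑chromen‑2‑one
Product: 18 (2R,3S)‑2‑(TBS‑oxy)‑3‑[(1S,2R,4S,5R)‑5‑(TBS‑oxy)‑2‑hydroxy‑4‑methylcyclohexyl]‑N‑methoxy‑N‑methylbutanamide
Conditions: MeNH(OMe)·HCl, AlMe3, CH2Cl2, 0 °C → rt
Reagents that add atoms: N,O‑dimethylhydroxylamine hydrochloride, CNOC.Cl
Why: Weinreb aminolysis with the aluminium amide formed from AlMe3 and the amine hydrochloride opens the lactone at the acyl carbon, which installs the N‑methoxy‑N‑methylamide without touching C12 and frees the C3 alcohol.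

Step 12
Reactants: 18 (2R,3S)‑2‑(TBS‑oxy)‑3‑[(1S,2R,4S,5R)‑5‑(TBS‑oxy)‑2‑hydroxy‑4‑methylcyclohexyl]‑N‑methoxy‑N‑methylbutanamide
Product: 19 (2R,3S)‑2‑(TBS‑oxy)‑3‑[(1S,4S,5R)‑5‑(TBS‑oxy)‑4‑methyl‑2‑oxocyclohexyl]‑N‑methoxy‑N‑methylbutanamide
Conditions: Dess–Martin periodinane, pyridine, CH2Cl2, rt
Reagents that add atoms: none
Why: Dess–Martin oxidation of the secondary C3 alcohol under buffered conditions restores the ketone, and the adjacent C10 centre is already in its thermodynamically preferred equatorial configuration.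

Step 13
Reactants: 19 (2R,3S)‑2‑(TBS‑oxy)‑3‑[(1S,4S,5R)‑5‑(TBS‑oxy)‑4‑methyl‑2‑oxocyclohexyl]‑N‑methoxy‑N‑methylbutanamide
Product: 23 (2R,3S)‑2‑(TBS‑oxy)‑3‑[(1S,4S,5R)‑5‑(TBS‑oxy)‑4‑methyl‑3‑methylidene‑2‑oxocyclohexyl]‑N‑methoxy‑N‑methylbutanamide, via lithium enolate 20 (not isolated), via Mannich base 21 (not isolated), via ammonium iodide 22 (not isolated)
Conditions: LiN(SiMe3)2, THF, −78 °C; then Me2N=CH2+ I−, −78 → 0 °C; then MeI, rt; then aq. NaHCO3, CH2Cl2, rt
Reagents that add atoms: N,N‑dimethylmethyleneiminium iodide, C=[N+](C)C.[I-]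
Why: Kinetic enolisation at the unsubstituted C4 methylene followed by a Mannich reaction with the iminium salt, quaternisation and E1cB loss of trimethylamine (Eschenmoser methylenation) gives the exocyclic enone, since the tertiary C10 is deprotonated more slowly and could not lead to an alkene.

Step 14
Reactants: 23 (2R,3S)‑2‑(TBS‑oxy)‑3‑[(1S,4S,5R)‑5‑(TBS‑oxy)‑4‑methyl‑3‑methylidene‑2‑oxocyclohexyl]‑N‑methoxy‑N‑methylbutanamide, 24 (2‑methylidenepropane‑1,3‑diyl)bis(trimethylsilane)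
Product: 27 trans‑fused C3 carbinol (3S,4S,7S,8R,10S,11S,12R) with C1=C16 methylidene, via trichlorotitanium enolate 25 (not isolated), via keto allylsilane 26 (not isolated)
Conditions: TiCl4, CH2Cl2, −78 °C; then i‑PrOH, i‑Pr2NEt (cat.), −78 → −30 °C; then TiCl4, −78 → −40 °C; aq. NaHCO3
Reagents that add atoms: none
Why: TiCl4 activates the exocyclic enone and the bis‑allylsilane adds through its methylene terminus to C5 (Hosomi–Sakurai conjugate allylation, SE2'), which forms C5–C6, expels Me3SiCl and leaves the trichlorotitanium enolate 25 whose side arm is a new allylsilane with C2 as its nucleophilic terminus. Protonation with i‑PrOH and amine‑shuttled enolate/ketone exchange should let C4 settle with C5 equatorial, trans to the C7 methyl and free of a 1,3‑diaxial contact with the C8 silyloxy group, so this centre is under thermodynamic and not kinetic control. Fresh TiCl4 then triggers the intramolecular allylsilane–ketone addition, a 6‑exo‑trig closure on the C3 carbonyl that forms C2–C3 and releases the C1=C16 methylene. The chair‑like closure from the equatorial tether with equatorial entry of C2, as in Lewis‑acid allylations of cyclohexanones, should give the trans ring fusion with the titanium‑bound oxygen axial (C3 S), away from the two equatorial alpha substituents. The closest known reactions are the conjugate allylation of alpha‑methylene ketones and the Lewis‑acid cyclisation of keto allylsilanes derived from 2‑(silylmethyl)allyl conjunctive reagents. The step needs 1,4‑ before 1,2‑addition and the correct C4 configuration, which the unhindered methylene beside a doubly flanked ketone and the all‑equatorial carbon substituents of ring B should secure, whereas C3 is erased in step 15.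

Step 15
Reactants: 27 trans‑fused C3 carbinol
Product: 28 diene Weinreb amide (4S,7S,8R,10S,11S,12R) with the C16=C1–C2=C3 diene
Conditions: Burgess reagent (MeO2C–N–SO2–NEt3 inner salt), toluene, 70 °C
Reagents that add atoms: none
Why: Burgess dehydration is a syn‑elimination, and in the trans‑fused carbinol the axial C3 oxygen has a cis hydrogen only at C2 because H4 and H10 are antiperiplanar to it, so the conjugated C16=C1–C2=C3 diene should form regiospecifically.

Step 16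
Reactants: 28 diene Weinreb amide, 29 2‑methylprop‑1‑enylmagnesium bromide
Product: 31 8,12‑bis(TBS‑oxy) dienone with the C13 ketone and C14=C15 alkene, via magnesium hemiaminal 30 (not isolated)
Conditions: THF, −20 → 0 °C; aq. NH4Cl
Reagents that add atoms: none
Why: Addition of the alkenyl Grignard reagent to the Weinreb amide stops at the chelated tetrahedral adduct, which collapses to the enone only on work‑up, so that over‑addition and conjugate addition are avoided and C12 is untouched.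

Step 17
Reactants: 31 8,12‑bis(TBS‑oxy) dienone
Product: 32 8,12‑diol
Conditions: HF·pyridine, pyridine, THF, 0 °C → rt
Reagents that add atoms: none
Why: Buffered hydrogen fluoride removes both silyl ethers without the basic conditions that could epimerise the alpha‑hydroxy ketone or shift the diene.

Step 18
Reactants: 32 8,12‑diol
Product: 33 target CNP0302999.1 (4S,7S,8R,10S,11S,12R)‑8,12‑diacetate
Conditions: Ac2O, pyridine, 4‑(dimethylamino)pyridine (cat.), CH2Cl2, 0 °C → rt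
Reagents that add atoms: acetic anhydride, CC(=O)OC(C)=O
Why: Acylation of both secondary alcohols with acetic anhydride under nucleophilic catalysis gives the diacetate target without affecting any stereocentre.

Compound list
1 | 2‑methylcyclohex‑2‑en‑1‑one | CC1=CCCCC1=O | starting material
2 | (R)‑2‑methylcyclohex‑2‑en‑1‑ol | CC1=CCCC[C@H]1O | intermediate
3 | (R)‑tert‑butyldimethyl[(2‑methylcyclohex‑2‑en‑1‑yl)oxy]silane | CC1=CCCC[C@H]1O[Si](C)(C)C(C)(C)C | intermediate
4 | (R)‑4‑(TBS‑oxy)‑3‑methylcyclohex‑2‑en‑1‑one | CC1=CC(=O)CC[C@H]1O[Si](C)(C)C(C)(C)C | intermediate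
5 | lithium cross‑conjugated dienolate of 4 (O–Li on C3; C3=C10 and C4=C7) | CC1=CC(O[Li])=CC[C@H]1O[Si](C)(C)C(C)(C)C | intermediate
6 | (4R)‑4‑(TBS‑oxy)‑3‑methyl‑6‑(phenylsulfanyl)cyclohex‑2‑en‑1‑one (C6 epimers) | CC1=CC(=O)C(Sc2ccccc2)C[C@H]1O[Si](C)(C)C(C)(C)C | intermediate
7 | (4R,5S)‑4‑(TBS‑oxy)‑5‑methyl‑2‑(phenylsulfanyl)cyclohexan‑1‑one (C2 epimers) | C[C@H]1CC(=O)C(Sc2ccccc2)C[C@H]1O[Si](C)(C)C(C)(C)C | intermediate
8 | (4R,5S)‑4‑(TBS‑oxy)‑5‑methyl‑2‑(phenylsulfinyl)cyclohexan‑1‑one | C[C@H]1CC(=O)C(S(=O)c2ccccc2)C[C@H]1O[Si](C)(C)C(C)(C)C | intermediate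
9 | (4S,5S)‑4‑(TBS‑oxy)‑5‑methylcyclohex‑2‑en‑1‑one | C[C@H]1CC(=O)C=C[C@H]1O[Si](C)(C)C(C)(C)C | intermediate
10 | methyl (E)‑but‑2‑enoate | C/C=C/C(=O)OC | starting material
11 | lithium (4R,5S)‑4‑(TBS‑oxy)‑5‑methylcyclohex‑1‑en‑1‑olate | C[C@H]1CC(O[Li])=CC[C@H]1O[Si](C)(C)C(C)(C)C | intermediate
12 | methyl (3R)‑3‑[(1S,4S,5R)‑5‑(TBS‑oxy)‑4‑methyl‑2‑oxocyclohexyl]butanoate | C[C@H]1CC(=O)[C@H]([C@H](C)CC(=O)OC)C[C@H]1O[Si](C)(C)C(C)(C)C | intermediate
13 | methyl (3R)‑3‑[(1S,2R,4S,5R)‑5‑(TBS‑oxy)‑2‑hydroxy‑4‑methylcyclohexyl]butanoate | C[C@H]1C[C@@H](O)[C@H]([C@H](C)CC(=O)OC)C[C@H]1O[Si](C)(C)C(C)(C)C | intermediate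
14 | (4R,4aS,6R,7S,8aR)‑6‑(TBS‑oxy)‑4,7‑dimethyloctahydro‑2H‑chromen‑2‑one | C[C@H]1C[C@H]2OC(=O)C[C@@H](C)[C@@H]2C[C@H]1O[Si](C)(C)C(C)(C)C | intermediate
15 | potassium enolate of lactone 14 (O–K on C13; C12=C13) | C[C@H]1C[C@H]2OC(O[K])=C[C@@H](C)[C@@H]2C[C@H]1O[Si](C)(C)C(C)(C)C | intermediate
16 | (3R,4S,4aS,6R,7S,8aR)‑6‑(TBS‑oxy)‑3‑hydroxy‑4,7‑dimethyloctahydro‑2H‑chromen‑2‑one | C[C@H]1C[C@H]2OC(=O)[C@H](O)[C@@H](C)[C@@H]2C[C@H]1O[Si](C)(C)C(C)(C)C | intermediate
17 | (3R,4S,4aS,6R,7S,8aR)‑3,6‑bis(TBS‑oxy)‑4,7‑dimethyloctahydro‑2H‑chromen‑2‑one | C[C@H]1C[C@H]2OC(=O)[C@H](O[Si](C)(C)C(C)(C)C)[C@@H](C)[C@@H]2C[C@H]1O[Si](C)(C)C(C)(C)C | intermediate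
18 | (2R,3S)‑2‑(TBS‑oxy)‑3‑[(1S,2R,4S,5R)‑5‑(TBS‑oxy)‑2‑hydroxy‑4‑methylcyclohexyl]‑N‑methoxy‑N‑methylbutanamide | C[C@H]1C[C@@H](O)[C@H]([C@H](C)[C@@H](O[Si](C)(C)C(C)(C)C)C(=O)N(C)OC)C[C@H]1O[Si](C)(C)C(C)(C)C | intermediate
19 | (2R,3S)‑2‑(TBS‑oxy)‑3‑[(1S,4S,5R)‑5‑(TBS‑oxy)‑4‑methyl‑2‑oxocyclohexyl]‑N‑methoxy‑N‑methylbutanamide | C[C@H]1CC(=O)[C@H]([C@H](C)[C@@H](O[Si](C)(C)C(C)(C)C)C(=O)N(C)OC)C[C@H]1O[Si](C)(C)C(C)(C)C | intermediate
20 | lithium C3–C4 enolate of 19 | C[C@H]1C=C(O[Li])[C@H]([C@H](C)[C@@H](O[Si](C)(C)C(C)(C)C)C(=O)N(C)OC)C[C@H]1O[Si](C)(C)C(C)(C)C | intermediate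
21 | C4‑(dimethylaminomethyl) derivative of 19 (C4 epimers) | C[C@H]1C(CN(C)C)C(=O)[C@H]([C@H](C)[C@@H](O[Si](C)(C)C(C)(C)C)C(=O)N(C)OC)C[C@H]1O[Si](C)(C)C(C)(C)C | intermediate
22 | C4‑(trimethylammoniomethyl) derivative of 19, iodide | C[C@H]1C(C[N+](C)(C)C)C(=O)[C@H]([C@H](C)[C@@H](O[Si](C)(C)C(C)(C)C)C(=O)N(C)OC)C[C@H]1O[Si](C)(C)C(C)(C)C.[I-] | intermediate
23 | (2R,3S)‑2‑(TBS‑oxy)‑3‑[(1S,4S,5R)‑5‑(TBS‑oxy)‑4‑methyl‑3‑methylidene‑2‑oxocyclohexyl]‑N‑methoxy‑N‑methylbutanamide (key‑step precursor) | C=C1[C@H](C)[C@H](O[Si](C)(C)C(C)(C)C)C[C@@H]([C@H](C)[C@@H](O[Si](C)(C)C(C)(C)C)C(=O)N(C)OC)C1=O | intermediate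
24 | (2‑methylidenepropane‑1,3‑diyl)bis(trimethylsilane) | C=C(C[Si](C)(C)C)C[Si](C)(C)C | starting material
25 | trichlorotitanium C3–C4 enolate carrying the C5–C6–C1(=CH2)–CH2SiMe3 arm on C4 | C[C@H]1C(CCC(=C)C[Si](C)(C)C)=C(O[Ti](Cl)(Cl)Cl)[C@H]([C@H](C)[C@@H](O[Si](C)(C)C(C)(C)C)C(=O)N(C)OC)C[C@H]1O[Si](C)(C)C(C)(C)C | intermediate
26 | (4S)‑keto allylsilane: C3 ketone with equatorial C4–CH2CH2C(=CH2)CH2SiMe3 | C[C@H]1[C@H](CCC(=C)C[Si](C)(C)C)C(=O)[C@H]([C@H](C)[C@@H](O[Si](C)(C)C(C)(C)C)C(=O)N(C)OC)C[C@H]1O[Si](C)(C)C(C)(C)C | intermediate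
27 | trans‑fused carbinol (3S,4S,7S,8R,10S,11S,12R): ring A with C1=C16 methylidene and axial C3–OH, ring B with C7 methyl and C8 OTBS, C10 side chain CH(Me)–CH(OTBS)–C(O)N(OMe)Me | C=C1C[C@]2(O)[C@@H](CC1)[C@H](C)[C@H](O[Si](C)(C)C(C)(C)C)C[C@H]2[C@H](C)[C@@H](O[Si](C)(C)C(C)(C)C)C(=O)N(C)OC | intermediate
28 | diene Weinreb amide (4S,7S,8R,10S,11S,12R) with the C16=C1–C2=C3 diene | C=C1C=C2[C@@H](CC1)[C@H](C)[C@H](O[Si](C)(C)C(C)(C)C)C[C@H]2[C@H](C)[C@@H](O[Si](C)(C)C(C)(C)C)C(=O)N(C)OC | intermediate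
29 | 2‑methylprop‑1‑enylmagnesium bromide | CC(C)=C[Mg]Br | starting material
30 | magnesium hemiaminal at C13 (chelated tetrahedral adduct) | C=C1C=C2[C@@H](CC1)[C@H](C)[C@H](O[Si](C)(C)C(C)(C)C)C[C@H]2[C@H](C)[C@@H](O[Si](C)(C)C(C)(C)C)C(O[Mg]Br)(N(C)OC)C=C(C)C | intermediate
31 | 8,12‑bis(TBS‑oxy) dienone (4S,7S,8R,10S,11S,12R) with the C13 ketone and C14=C15(Me)2 | C=C1C=C2[C@@H](CC1)[C@H](C)[C@H](O[Si](C)(C)C(C)(C)C)C[C@H]2[C@H](C)[C@@H](O[Si](C)(C)C(C)(C)C)C(=O)C=C(C)C | intermediate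
32 | 8,12‑diol (4S,7S,8R,10S,11S,12R) | C=C1C=C2[C@@H](CC1)[C@H](C)[C@H](O)C[C@H]2[C@H](C)[C@@H](O)C(=O)C=C(C)C | intermediate
33 | CNP0302999.1, (4S,7S,8R,10S,11S,12R)‑8,12‑diacetate | C=C1C=C2[C@@H](CC1)[C@H](C)[C@H](OC(C)=O)C[C@H]2[C@H](C)[C@@H](OC(C)=O)C(=O)C=C(C)C | target

Total step count: 18. Longest linear sequence: 18 steps (1 to 33); 10, 24 and 29 are purchased.

Steps most likely to fail

1. Step 14 (key step). What may go wrong: protodesilylation of the pendant allylsilane before ring closure, incomplete equilibration at C4, poor facial selectivity in the addition to C3, or attack of the titanium alkoxide on the amide. Fallback (a Robinson‑type annulation followed by olefination): starting from 23, a Mukaiyama–Michael addition of 2‑(trimethylsilyloxy)propene (TiCl4, CH2Cl2, −78 °C) gives the 1,5‑diketone F1. NaOMe in MeOH equilibrates C4 to the equatorial epimer and effects the intramolecular aldol condensation to the bicyclic enone F2. Wittig methylenation of the C1 ketone (Ph3P=CH2, THF, 0 °C) then gives diene 28, where the route is rejoined with steps 14 and 15 bypassed.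

2. Step 7. What may go wrong: competing 1,2‑reduction of the enone, sluggish addition of the borane‑complexed enolate to the crotonate, or erosion of the C10/C11 selectivity through an open transition state. Fallback: starting from 9, rhodium‑catalysed 1,4‑hydrosilylation (Et3SiH, RhCl(PPh3)3, THF, 50 °C) gives the isolable triethylsilyl enol ether F3. Cleavage with MeLi (THF, 0 °C) releases the borane‑free lithium enolate 11, which is added to 10 at −78 °C to return to 12.

3. Step 9. What may go wrong: poor or reversed facial selectivity of the enolate oxidation at C12, since the C11 methyl is only pseudoequatorial in the rigid lactone. Fallback: starting from 14, the oxidation is accepted as it comes and the C12 epimer F4 is separated and inverted by a Mitsunobu reaction (4‑nitrobenzoic acid, PPh3, diisopropyl azodicarboxylate, THF) to the 4‑nitrobenzoate F5. Mild methanolysis (K2CO3, MeOH, 0 °C, then pyridinium p‑toluenesulfonate to re‑close any opened lactone) returns to 16.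

Further compounds
F1 | step 14 | (4S)‑1,5‑diketone: C4‑(3‑oxobutyl) analogue of 19 | C[C@H]1[C@H](CCC(C)=O)C(=O)[C@H]([C@H](C)[C@@H](O[Si](C)(C)C(C)(C)C)C(=O)N(C)OC)C[C@H]1O[Si](C)(C)C(C)(C)C
F2 | step 14 | bicyclic enone (C1 ketone conjugated with C2=C3) Weinreb amide (4S,7S,8R,10S,11S,12R) | O=C1C=C2[C@@H](CC1)[C@H](C)[C@H](O[Si](C)(C)C(C)(C)C)C[C@H]2[C@H](C)[C@@H](O[Si](C)(C)C(C)(C)C)C(=O)N(C)OC
F3 | step 7 | (4R,5S)‑4‑(TBS‑oxy)‑5‑methyl‑1‑(triethylsilyloxy)cyclohex‑1‑ene | CC[Si](CC)(CC)OC1=CC[C@@H](O[Si](C)(C)C(C)(C)C)[C@@H](C)C1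
F4 | step 9 | (3S,4S,4aS,6R,7S,8aR)‑6‑(TBS‑oxy)‑3‑hydroxy‑4,7‑dimethyloctahydro‑2H‑chromen‑2‑one (C12 epimer of 16) | C[C@H]1C[C@H]2OC(=O)[C@@H](O)[C@@H](C)[C@@H]2C[C@H]1O[Si](C)(C)C(C)(C)C
F5 | step 9 | 4‑nitrobenzoate of 16 (C12 R) | C[C@H]1C[C@H]2OC(=O)[C@H](OC(=O)c3ccc(cc3)[N+](=O)[O-])[C@@H](C)[C@@H]2C[C@H]1O[Si](C)(C)C(C)(C)C
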